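**Retrosynthetic overview**
- Nortopsentin A is 2,4-bis(6-bromoindol-3-yl)imidazole. The imidazole is cut into an N1–C2–N3 amidine (6-bromoindole-3-carboxamidine), a C4–C5 two-carbon unit, and the bond from imidazole C4 to C3 of the second 6-bromoindole.
- Enabling feature: imidazole C4 is bonded to C3 of a free N–H indole (the nucleophilic enamine β-carbon of the pyrrole ring) and C5 carries only H. C4–C5 is therefore glyoxal at its own oxidation level, and the whole assembly is redox-neutral (loss of 2 H2O).
- Key step: amidine + glyoxal + 6-bromoindole in one pot. The cyclic bis-hemiaminal ionises to an N-amidino iminium ion, C3 of the indole forms the C4–C3' bond, and dehydration aromatises the ring.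
- The amidine comes from 6-bromoindole by C3 cyanation and Pinner amination, so both halves derive from one commercial indole.
- Ring order: both indole rings are bought; the imidazole is the only ring formed, last, together with the C4–C3' bond.

Key step: step 3

Remark: the target has no stereocentre, axis or configurable double bond, so the achiral compound is the required single species and no stereocontrol is needed.

**Step 1**
Reactants: 1 6-bromo-1H-indole
Product: 3 6-bromo-1H-indole-3-carbonitrile, via N-chlorosulfonyl carboxamide 2 (not isolated)
Conditions: ClSO2NCO (1.1 equiv), MeCN, 0 °C; then DMF, 0 °C to rt; ice-water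
Reagents that add atoms: chlorosulfonyl isocyanate, O=C=NS(=O)(=O)Cl
Why: Electrophilic aromatic substitution at indole C3 by chlorosulfonyl isocyanate gives the N-chlorosulfonyl amide, which DMF dehydrates to the nitrile with loss of SO3 and HCl (the standard CSI cyanation of indoles); the C6–Br bond is inert.

**Step 2**
Reactants: 3 6-bromo-1H-indole-3-carbonitrile
Product: 5 6-bromo-1H-indole-3-carboximidamide hydrochloride, via imidate hydrochloride 4 (not isolated)
Conditions: HCl (g), EtOH–dioxane, 0 °C to rt; evaporate; NH3 (7 M in MeOH), rt to 40 °C
Reagents that add atoms: ammonia, N; hydrogen chloride, Cl; ethanol, CCO (its atoms stand in 4 only)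
Why: Pinner reaction: HCl activates the nitrile toward ethanol to give the imidate salt, and ammonia replaces ethoxide by addition–elimination to give the amidinium chloride; the 3-cyano group protects the indole from acid-induced oligomerisation.

**Step 3**
Reactants: 5 6-bromo-1H-indole-3-carboximidamide hydrochloride; 6 glyoxal (40% aq.); 1 6-bromo-1H-indole
Product: 9 nortopsentin A, via dihydroxyimidazoline 7 (not isolated), via hydroxy-indolylimidazoline 8 (not isolated)
Conditions: (i) 6 (1.05 equiv), NaOAc (1.0 equiv), MeOH–H2O, 0 °C to rt; (ii) 1 (1.5 equiv), AcOH–HFIP, 50 °C; aq. NaHCO3 work-up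
Reagents that add atoms: none
Why: Proposed new method: the liberated amidine condenses with both aldehyde groups of glyoxal to the cyclic bis-hemiaminal 7 (5-exo-trig closure of the second nitrogen onto the remaining aldehyde, the only ring closed), and in the weakly acidic, strongly ionising AcOH–HFIP medium 7 loses water to a 4H-imidazolium ion (a cyclic N-amidino iminium ion) that C3 of 6-bromoindole attacks in an aza-Friedel–Crafts step to give 8, whose second dehydration across C4–C5 aromatises the ring. The closest known reaction types are the three-component condensations of arylglyoxals with amidines or 2-aminoazines and indole or enol C-nucleophiles to C-substituted imidazoles, and the acid-catalysed amidoalkylation of indoles by cyclic N,O-hemiaminals such as 4,5-dihydroxy- and 4-alkoxyimidazolidin-2-ones; new here are glyoxal itself as the two-carbon unit and an amidine-derived bis-hemiaminal as the electrophile. No stereocentre survives, since both sp3 carbons of 7 and 8 become sp2 in 9. The step needs amidine-before-indole chemoselectivity toward glyoxal, which is secured by forming 7 at neutral pH before acid and indole are added; it needs C3 rather than N1 or C2 attack, which the enamine reactivity of the free N–H indole under acid provides; and it needs mono-arylation, which should follow because ionisation at the remaining hemiaminal carbon of 8 is followed by loss of the doubly activated C–H to the non-electrophilic aromatic imidazole faster than a second intermolecular arylation. The competing collapse of 7 to an imidazol-4-one is countered by having excess indole present in a non-basic medium at the moment the cation forms.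

**Compound list**
1 | 6-bromo-1H-indole | Brc1ccc2cc[nH]c2c1 | starting material
2 | 6-bromo-N-(chlorosulfonyl)-1H-indole-3-carboxamide | O=C(NS(=O)(=O)Cl)c1c[nH]c2cc(Br)ccc12 | intermediate
3 | 6-bromo-1H-indole-3-carbonitrile | N#Cc1c[nH]c2cc(Br)ccc12 | intermediate
4 | ethyl 6-bromo-1H-indole-3-carboximidate hydrochloride | CCOC(=N)c1c[nH]c2cc(Br)ccc12.Cl | intermediate
5 | 6-bromo-1H-indole-3-carboximidamide hydrochloride | NC(=N)c1c[nH]c2cc(Br)ccc12.Cl | intermediate
6 | glyoxal (ethanedial, 40% aqueous solution) | O=CC=O | starting material
7 | 2-(6-bromo-1H-indol-3-yl)-4,5-dihydro-1H-imidazole-4,5-diol (stereoisomer mixture, both centres lost later) | OC1NC(c2c[nH]c3cc(Br)ccc23)=NC1O | intermediate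
8 | 2,4-bis(6-bromo-1H-indol-3-yl)-4,5-dihydro-1H-imidazol-5-ol (stereoisomer mixture, both centres lost later) | OC1NC(c2c[nH]c3cc(Br)ccc23)=NC1c4c[nH]c5cc(Br)ccc45 | intermediate
9 | nortopsentin A, 2,4-bis(6-bromo-1H-indol-3-yl)-1H-imidazole | Brc1ccc2c(-c3c[nH]c(-c4c[nH]c5cc(Br)ccc45)n3)c[nH]c2c1 | target

**Step count**
Total steps: 3. Longest linear sequence: 3 steps (1 → 3 → 5 → 9); compound 1 enters a second time in step 3.

**Steps most likely to fail**

1. Step 3 (Proposed new method). Three processes may go wrong. The bis-hemiaminal may dehydrate and tautomerise to an imidazol-4-one before the C–C bond forms. The condensation may reverse and release glyoxal, which the indole then captures twice. A second arylation may occur at the remaining hemiaminal carbon. Fallback with known chemistry, setting out from 1 and 5 and returning at 9: Friedel–Crafts C3 acylation of 1 with chloroacetyl chloride (pyridine, dioxane, 60 °C) should give 1-(6-bromo-1H-indol-3-yl)-2-chloroethan-1-one F1. Condensation of F1 with amidine salt 5 (KHCO3, THF–H2O, reflux) should proceed by N-alkylation and ring closure to 2,4-bis(6-bromo-1H-indol-3-yl)-4,5-dihydro-1H-imidazol-4-ol F2, which dehydrates in the flask to 9 (the classical α-haloketone–amidine imidazole synthesis).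

2. Step 2. Alcoholysis of the electron-rich, vinylogous-cyanamide-like nitrile may stay incomplete, and adventitious water may hydrolyse the imidate to ester or amide. Fallback, setting out from 3 and returning at 5: addition of hydroxylamine (NH2OH·HCl, Na2CO3, EtOH, reflux) should give (Z)-6-bromo-N'-hydroxy-1H-indole-3-carboximidamide F3. O-Acetylation (Ac2O, AcOH, rt) should give the O-acetyl amidoxime F4. Reductive N–O cleavage with zinc dust in AcOH, which leaves the aryl bromide alone, followed by HCl in dioxane should deliver 5.

3. Step 1. The indole may be carbamoylated at nitrogen or oligomerised by the acid set free, and dehydration of the sulfonyl amide may stop at the primary amide. Fallback, setting out from 1 and returning at 3: C3 acylation with trichloroacetyl chloride (pyridine, THF, rt to 60 °C) should give 1-(6-bromo-1H-indol-3-yl)-2,2,2-trichloroethan-1-one F5. Haloform-type ammonolysis (NH3, MeOH–THF, rt) should give 6-bromo-1H-indole-3-carboxamide F6. Dehydration (POCl3, MeCN, 60 °C) should give nitrile 3.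

**Further compounds**
F1 | step 3 | 1-(6-bromo-1H-indol-3-yl)-2-chloroethan-1-one | O=C(CCl)c1c[nH]c2cc(Br)ccc12
F2 | step 3 | 2,4-bis(6-bromo-1H-indol-3-yl)-4,5-dihydro-1H-imidazol-4-ol (racemic) | OC1(c2c[nH]c3cc(Br)ccc23)CNC(c4c[nH]c5cc(Br)ccc45)=N1
F3 | step 2 | (Z)-6-bromo-N'-hydroxy-1H-indole-3-carboximidamide | N/C(=N\O)c1c[nH]c2cc(Br)ccc12
F4 | step 2 | (Z)-N'-acetoxy-6-bromo-1H-indole-3-carboximidamide | CC(=O)O/N=C(\N)c1c[nH]c2cc(Br)ccc12
F5 | step 1 | 1-(6-bromo-1H-indol-3-yl)-2,2,2-trichloroethan-1-one | O=C(c1c[nH]c2cc(Br)ccc12)C(Cl)(Cl)Cl
F6 | step 1 | 6-bromo-1H-indole-3-carboxamide | NC(=O)c1c[nH]c2cc(Br)ccc12
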